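Numbering (labdane): ring A = C1–C5 + C10 (C4 carries the gem-dimethyl group); ring B = C5–C10 (C6 = CH–OAc, C7 = CH2, C8 = CH–CH3, C9 = spiro carbon, C10 = C–CH3); side chain C11–C16 (C13 = second spiro carbon, C15 = lactone C=O, C16 = OCH2).
End game, backwards: acetate ⇒ 6β-alcohol; γ-lactone ⇒ 15,16-diol (oxidation at C15); tetrahydrofuran C13–O ⇒ 5-exo opening of a (13R)-13,16-epoxide by the C9 hydroxyl; C11–C12 ⇒ 9α,11-epoxide + allyl dianion of 3-methylbut-3-en-1-ol; epoxide ⇒ C9=C11 methylene ⇒ C9 ketone; C6–OH ⇒ C6 ketone ⇒ C6 nitro.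
Enabling feature: in ring B the two oxygen-bearing carbons C6 and C9 are 1,4 to each other, with C7–C8 on one side and the ring fusion C5–C10 on the other; at the nitro/ketone oxidation level ring B is the [4+2] retron of a 2-aminodiene C7=C8–C9(N)=C10 and a nitroalkene C5=C6, and C1–C4 of ring A are the tether between them.
Key disconnection: C5–C10 and C6–C7 in one operation, by an amine-catalysed double Michael reaction (formal intramolecular Diels–Alder reaction) of the acyclic, racemic nitro dienone 15; the racemic C10–H centre and the E/Z enamines converge on one quaternary configuration.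
Order of ring formation: rings A and B together (step 8: ring A through C5–C10, then ring B through C6–C7), then the tetrahydrofuran ring (step 14), then the γ-lactone (step 15).

Key step: step 8

Remark (assumption): the facial sense of induction of the (S)-diamine catalyst in step 8 and of the (R,R)-ligand in step 14 is assigned by analogy with the parent reaction classes; if it proved opposite, the commercially available antipode would be used with no other change. For the amine auxiliary in the fallback of step 8, commercially available as either enantiomer, the sense is not assigned in advance.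

Step 1
Reactants: 1 isobutyronitrile; 2 1,3-dibromopropane
Product: 4 5-bromo-2,2-dimethylpentanenitrile, via lithiated isobutyronitrile 3 (not isolated)
Conditions: LiN(i-Pr)2, THF, −78 °C; then 2 (3 equiv), −78 °C → rt
Reagents that add atoms: none
Why: α-Alkylation (SN2) of the lithiated nitrile with the dibromide in excess should stop at monoalkylation and places the gem-dimethyl carbon C4 next to the future C5; no stereocentre is formed.

Step 2
Reactants: 5 N-methoxy-N-methylpropanamide; 4 5-bromo-2,2-dimethylpentanenitrile
Product: 7 6-cyano-N-methoxy-N,2,6-trimethylheptanamide (racemic), via lithium enolate 6 (not isolated)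
Conditions: LiN(i-Pr)2, THF, −78 °C; then 4, DMPU, −78 → 0 °C
Reagents that add atoms: none
Why: Amide enolate alkylation (SN2) with the primary bromide forms the C1–C10 bond; the new stereocentre is left racemic on purpose because step 8 erases and resets it, and the tertiary nitrile has no α-hydrogen and should be inert.

Step 3
Reactants: 7 6-cyano-N-methoxy-N,2,6-trimethylheptanamide; 8 isopropenylmagnesium bromide CH2=C(CH3)MgBr
Product: 9 2,2,6,8-tetramethyl-7-oxonon-8-enenitrile (racemic)
Conditions: THF, 0 °C; then 1 M HCl
Reagents that add atoms: none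
Why: Weinreb ketone synthesis, in which chelation prevents over-addition until the acidic work-up, while the hindered tertiary nitrile should not compete at 0 °C.

Step 4
Reactants: 9 2,2,6,8-tetramethyl-7-oxonon-8-enenitrile
Product: 10 7-hydroxy-2,2,6,8-tetramethylnon-8-enal (mixture of stereoisomers)
Conditions: i-Bu2AlH (3.5 equiv), CH2Cl2, −78 → −20 °C; then aq. potassium sodium tartrate
Reagents that add atoms: water, O
Why: The aluminium hydride reduces the enone 1,2 to the allylic alcohol (a temporary lower oxidation level that masks the vinyl ketone) and the nitrile to the aldehyde after hydrolytic work-up; the carbinol centre is formed unselectively and is removed in step 6.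

Step 5
Reactants: 10 7-hydroxy-2,2,6,8-tetramethylnon-8-enal; 11 nitromethane
Product: 12 2,4,8,8-tetramethyl-10-nitrodec-1-ene-3,9-diol (mixture of stereoisomers)
Conditions: 11 (10 equiv), KOt-Bu (10 mol %), THF/t-BuOH, 0 °C → rt
Reagents that add atoms: none
Why: Henry (nitroaldol) reaction of the non-enolisable neopentyl-type aldehyde, run at the allylic alcohol stage because a vinyl ketone would take up nitromethane by Michael addition; the new carbinol centre is lost in step 7.

Step 6
Reactants: 12 2,4,8,8-tetramethyl-10-nitrodec-1-ene-3,9-diol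
Product: 13 9-hydroxy-2,4,8,8-tetramethyl-10-nitrodec-1-en-3-one (mixture of stereoisomers)
Conditions: MnO2 (20 equiv), CH2Cl2, rt
Reagents that add atoms: none
Why: MnO2 oxidises allylic alcohols selectively, so it should give the isopropenyl ketone and leave the saturated β-nitro alcohol untouched.

Step 7
Reactants: 13 9-hydroxy-2,4,8,8-tetramethyl-10-nitrodec-1-en-3-one
Product: 15 (E)-2,4,8,8-tetramethyl-10-nitrodeca-1,9-dien-3-one (racemic at C4 of the chain), via mesylate 14 (not isolated)
Conditions: MsCl, Et3N, CH2Cl2, −20 → 0 °C
Reagents that add atoms: none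
Why: Mesylation of the β-nitro alcohol and E1cB elimination (dehydration of a Henry adduct) should give the conjugated nitroalkene in its thermodynamically favoured E geometry.

Step 8
Reactants: 15 (E)-2,4,8,8-tetramethyl-10-nitrodeca-1,9-dien-3-one
Product: 18 (2R,4S,4aS,8aS)-2,5,5,8a-tetramethyl-4-nitrooctahydronaphthalen-1(2H)-one, via dienamine 16 (not isolated), via iminium nitronate 17 (not isolated)
Conditions: (S)-N1,N1-diethyl-3,3-dimethylbutane-1,2-diamine triflate salt (20 mol %), 3-nitrobenzoic acid (20 mol %), CHCl3, 40 °C; then aq. NaHCO3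
Reagents that add atoms: none
Why: Proposed new method: the protonated chiral primary–tertiary diamine condenses with the enone carbonyl of 15 and, by iminium–enamine tautomerism, gives the cross-conjugated 2-aminodiene 16 as rapidly interconverting isomers (which erases the racemic C–H centre next to the carbonyl), whose tetrasubstituted enamine carbon C10 adds to the nitroalkene β-carbon C5 (ring A, 6-exo-trig), after which the nitronate carbon C6 of 17 adds to the terminal carbon C7 of the α,β-unsaturated iminium ion (ring B, 6-endo-trig, the C6–C7 bond) and hydrolysis releases 18 and the catalyst, overall a formal intramolecular Diels–Alder reaction. The closest known reaction types are the primary-amine-catalysed enamine–iminium double Michael ([4+2]) reaction of enones with nitroalkenes and the deracemising Michael addition of α-branched ketones through their more substituted secondary enamines, which builds quaternary carbons; new here are the intramolecular setting and the branched α'-position. C10 (quaternary) and C5 are set in the first bond formation: the ammonium arm of the catalyst hydrogen-bonds the nitro group and its tert-butyl group shields one enamine face (absolute control), while the chair-like tether with the nitrovinyl group equatorial and the synclinal, endo-like approach should give the trans ring fusion. C6 and C8 are formed under equilibrating conditions and should settle as the equatorial nitro and equatorial methyl epimers, and C6 is destroyed in step 9 in any case. The selectivity needed is trans- over cis-decalin and one enantiomer from a racemic, geometrically mixed precursor; it is secured by the dynamic enamine geometry (only the isomer with the tether on the outside of the diene can reach the bicyclic transition state), by the matched polarity (nucleophilic C10 opposite electrophilic C5, nucleophilic C6 opposite electrophilic C7) and by the gem-dimethyl group on the tether, which favours ring closure.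

Step 9
Reactants: 18 (2R,4S,4aS,8aS)-2,5,5,8a-tetramethyl-4-nitrooctahydronaphthalen-1(2H)-one
Product: 20 (2R,4aS,8aS)-2,5,5,8a-tetramethyloctahydronaphthalene-1,4-dione, via sodium nitronate 19 (not isolated)
Conditions: NaOMe, MeOH, 0 °C; then O3, CH2Cl2/MeOH, −78 °C; N2 purge
Reagents that add atoms: ozone, [O-][O+]=O
Why: Oxidative Nef reaction, in which ozone cleaves the nitronate C=N bond to give the C6 ketone without acid; the substrate has no alkene, and the basic first stage keeps C8 at the equatorial-methyl configuration.

Step 10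
Reactants: 20 (2R,4aS,8aS)-2,5,5,8a-tetramethyloctahydronaphthalene-1,4-dione
Product: 21 (2R,4R,4aS,8aS)-4-hydroxy-2,5,5,8a-tetramethyloctahydronaphthalen-1(2H)-one
Conditions: LiBH(s-Bu)3 (1.05 equiv), THF, −78 °C; then H2O
Reagents that add atoms: none
Why: Chemo- and stereoselective ketone reduction: the bulky hydride attacks along the equatorial direction, at C6 from the open α face (the β face carries two syn-axial methyl groups) to give the axial 6β-alcohol (6R), whereas the C9 carbonyl, flanked by a quaternary and a tertiary carbon with the angular methyl across its equatorial trajectory, should remain.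

Step 11
Reactants: 21 (2R,4R,4aS,8aS)-4-hydroxy-2,5,5,8a-tetramethyloctahydronaphthalen-1(2H)-one
Product: 22 (1R,3R,4aS,8aS)-3,4a,8,8-tetramethyl-4-methylidenedecahydronaphthalen-1-ol
Conditions: Ph3PCH3Br (4 equiv), KOt-Bu (4 equiv), toluene, 90 °C
Reagents that add atoms: methyltriphenylphosphonium bromide, C[P+](c1ccccc1)(c1ccccc1)c1ccccc1.[Br-]
Why: Wittig methylenation under the forcing conditions used for hindered ketones, the free hydroxyl simply being deprotonated by excess base; C8 can epimerise under these conditions but already has the thermodynamic equatorial methyl.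

Step 12
Reactants: 22 (1R,3R,4aS,8aS)-3,4a,8,8-tetramethyl-4-methylidenedecahydronaphthalen-1-ol
Product: 23 (1R,2R,4R,4aS,8aS)-2,5,5,8a-tetramethyloctahydro-2H-spiro[naphthalene-1,2'-oxiran]-4-ol (9α,11-epoxide; oxirane oxygen anti to the angular methyl)
Conditions: 3-chloroperbenzoic acid (mCPBA), CH2Cl2, 0 °C
Reagents that add atoms: 3-chloroperbenzoic acid, OOC(=O)c1cccc(Cl)c1
Why: Prilezhaev epoxidation, in which the peracid should reach the exocyclic alkene from the α face, anti to the axial angular methyl on the neighbouring C10, which sets C9 with its oxygen α (9R) as the target requires.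

Step 13
Reactants: 23 (1R,2R,4R,4aS,8aS)-2,5,5,8a-tetramethyloctahydro-2H-spiro[naphthalene-1,2'-oxiran]-4-ol; 24 3-methylbut-3-en-1-ol
Product: 26 (5S,6R,8R,9R,10S)-labd-13(16)-ene-6β,9α,15-triol, via dilithio dianion 25 (not isolated)
Conditions: 24 (4 equiv), n-BuLi (8 equiv), TMEDA, Et2O/hexane, 0 °C → rt; then 23, −78 °C → rt; H2O
Reagents that add atoms: none
Why: Epoxide opening (SN2) by the 2-substituted allyllithium at the CH2 terminus C11, the only position open to substitution; the C9–O bond is untouched, so the tertiary 9α-alcohol keeps its configuration, and the two allyl termini are equivalent, so one constitution should result.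

Step 14
Reactants: 26 (5S,6R,8R,9R,10S)-labd-13(16)-ene-6β,9α,15-triol
Product: 28 (5S,6R,8R,9R,10S,13S)-9,13-epoxylabdane-6β,15,16-triol, via epoxide 27 (not isolated)
Conditions: VO(Oi-Pr)3 (2 mol %), N,N'-[(1R,2R)-cyclohexane-1,2-diyl]bis(N-hydroxy-2,2-diphenylacetamide) (4 mol %), PhC(CH3)2OOH, toluene, 0 °C → rt; then camphor-10-sulfonic acid (10 mol %), CH2Cl2, rt
Reagents that add atoms: cumene hydroperoxide, CC(C)(OO)c1ccccc1
Why: Hydroxyl-directed catalytic asymmetric epoxidation of the homoallylic alcohol (ligand control over the faces of the 1,1-disubstituted alkene) should give the (13R)-epoxide, and acid-catalysed 5-exo-tet opening by the C9 hydroxyl at the tertiary epoxide carbon with inversion closes the tetrahydrofuran ring with C13 in the S configuration and frees the C16 hydroxyl.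

Step 15
Reactants: 28 (5S,6R,8R,9R,10S,13S)-9,13-epoxylabdane-6β,15,16-triol
Product: 30 (5S,6R,8R,9R,10S,13S)-9,13-epoxy-6β-hydroxylabdan-15,16-olide (lactone C=O at C15), via lactol 29 (not isolated)
Conditions: 2,2,6,6-tetramethylpiperidine-1-oxyl (TEMPO, 20 mol %), PhI(OAc)2 (2.5 equiv), CH2Cl2, rt
Reagents that add atoms: none
Why: Oxidative lactonisation of a 1,4-diol, in which the oxoammonium oxidant should select the less hindered primary alcohol at C15 over the neopentyl C16 alcohol and the hindered axial C6 alcohol, the aldehyde being trapped by the C16 hydroxyl as a lactol and oxidised on; no stereocentre is touched.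

Step 16
Reactants: 30 (5S,6R,8R,9R,10S,13S)-9,13-epoxy-6β-hydroxylabdan-15,16-olide
Product: 31 (5S,6R,8R,9R,10S,13S)-6β-acetoxy-9,13-epoxylabdan-15,16-olide
Conditions: Ac2O, 4-(dimethylamino)pyridine, pyridine, rt → 40 °C
Reagents that add atoms: acetic anhydride, CC(=O)OC(C)=O
Why: Nucleophile-catalysed acylation of the hindered axial 6β-alcohol, the only free hydroxyl left; the amine bases are too weak to trigger β-elimination of the β-alkoxy lactone.

Compound list
1 | isobutyronitrile | CC(C)C#N | starting material
2 | 1,3-dibromopropane | BrCCCBr | starting material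
3 | lithiated isobutyronitrile | [Li]C(C)(C)C#N | intermediate (not isolated)
4 | 5-bromo-2,2-dimethylpentanenitrile | N#CC(C)(C)CCCBr | intermediate
5 | N-methoxy-N-methylpropanamide | CCC(=O)N(C)OC | starting material
6 | lithium enolate of 5 | CC=C(O[Li])N(C)OC | intermediate (not isolated)
7 | 6-cyano-N-methoxy-N,2,6-trimethylheptanamide (racemic) | CC(CCCC(C)(C)C#N)C(=O)N(C)OC | intermediate
8 | isopropenylmagnesium bromide | CC(=C)[Mg]Br | starting material
9 | 2,2,6,8-tetramethyl-7-oxonon-8-enenitrile (racemic) | CC(=C)C(=O)C(C)CCCC(C)(C)C#N | intermediate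
10 | 7-hydroxy-2,2,6,8-tetramethylnon-8-enal (stereoisomer mixture) | CC(=C)C(O)C(C)CCCC(C)(C)C=O | intermediate
11 | nitromethane | C[N+](=O)[O-] | starting material
12 | 2,4,8,8-tetramethyl-10-nitrodec-1-ene-3,9-diol (stereoisomer mixture) | CC(=C)C(O)C(C)CCCC(C)(C)C(O)C[N+](=O)[O-] | intermediate
13 | 9-hydroxy-2,4,8,8-tetramethyl-10-nitrodec-1-en-3-one (stereoisomer mixture) | CC(=C)C(=O)C(C)CCCC(C)(C)C(O)C[N+](=O)[O-] | intermediate
14 | 2,4,8,8-tetramethyl-10-nitro-3-oxodec-1-en-9-yl methanesulfonate | CC(=C)C(=O)C(C)CCCC(C)(C)C(OS(C)(=O)=O)C[N+](=O)[O-] | intermediate (not isolated)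
15 | (E)-2,4,8,8-tetramethyl-10-nitrodeca-1,9-dien-3-one (racemic) | CC(=C)C(=O)C(C)CCCC(C)(C)/C=C/[N+](=O)[O-] | intermediate
16 | 2-aminodiene (dienamine) from 15 and the (S)-diamine catalyst, mixed enamine geometry | C=C(C)C(N[C@@H](C(C)(C)C)CN(CC)CC)=C(C)CCCC(C)(C)/C=C/[N+](=O)[O-] | intermediate (not isolated)
17 | monocyclic iminium nitronate (ring A closed, catalyst bound) | C=C(C)C(=[NH+][C@@H](C(C)(C)C)CN(CC)CC)[C@@]1(C)CCCC(C)(C)[C@@H]1C=[N+]([O-])[O-] | intermediate (not isolated)
18 | (2R,4S,4aS,8aS)-2,5,5,8a-tetramethyl-4-nitrooctahydronaphthalen-1(2H)-one | [O-][N+](=O)[C@H]1C[C@@H](C)C(=O)[C@@]2(C)CCCC(C)(C)[C@H]12 | intermediate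
19 | sodium nitronate of 18 | [Na+].[O-][N+]([O-])=C1C[C@@H](C)C(=O)[C@@]2(C)CCCC(C)(C)[C@H]12 | intermediate (not isolated)
20 | (2R,4aS,8aS)-2,5,5,8a-tetramethyloctahydronaphthalene-1,4-dione | O=C1C[C@@H](C)C(=O)[C@@]2(C)CCCC(C)(C)[C@H]12 | intermediate
21 | (2R,4R,4aS,8aS)-4-hydroxy-2,5,5,8a-tetramethyloctahydronaphthalen-1(2H)-one | O[C@@H]1C[C@@H](C)C(=O)[C@@]2(C)CCCC(C)(C)[C@H]12 | intermediate
22 | (1R,3R,4aS,8aS)-3,4a,8,8-tetramethyl-4-methylidenedecahydronaphthalen-1-ol | O[C@@H]1C[C@@H](C)C(=C)[C@@]2(C)CCCC(C)(C)[C@H]12 | intermediate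
23 | (1R,2R,4R,4aS,8aS)-2,5,5,8a-tetramethyloctahydro-2H-spiro[naphthalene-1,2'-oxiran]-4-ol | O[C@@H]1C[C@@H](C)[C@]3(CO3)[C@@]2(C)CCCC(C)(C)[C@H]12 | intermediate
24 | 3-methylbut-3-en-1-ol | CC(=C)CCO | starting material
25 | dilithio dianion of 24 | [Li]CC(=C)CCO[Li] | intermediate (not isolated)
26 | (5S,6R,8R,9R,10S)-labd-13(16)-ene-6β,9α,15-triol | O[C@@H]1C[C@@H](C)[C@](O)(CCC(=C)CCO)[C@@]2(C)CCCC(C)(C)[C@H]12 | intermediate
27 | (13R)-13,16-epoxide of 26 | O[C@@H]1C[C@@H](C)[C@](O)(CC[C@@]3(CCO)CO3)[C@@]2(C)CCCC(C)(C)[C@H]12 | intermediate (not isolated)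
28 | (5S,6R,8R,9R,10S,13S)-9,13-epoxylabdane-6β,15,16-triol | O[C@@H]1C[C@@H](C)[C@]2(CC[C@](CCO)(CO)O2)[C@@]2(C)CCCC(C)(C)[C@H]12 | intermediate
29 | 15,16-lactol of 28 (C15 epimers) | O[C@@H]1C[C@@H](C)[C@]2(CC[C@]3(COC(O)C3)O2)[C@@]2(C)CCCC(C)(C)[C@H]12 | intermediate (not isolated)
30 | (5S,6R,8R,9R,10S,13S)-9,13-epoxy-6β-hydroxylabdan-15,16-olide | O[C@@H]1C[C@@H](C)[C@]2(CC[C@]3(COC(=O)C3)O2)[C@@]2(C)CCCC(C)(C)[C@H]12 | intermediate
31 | (5S,6R,8R,9R,10S,13S)-6β-acetoxy-9,13-epoxylabdan-15,16-olide | CC(=O)O[C@@H]1C[C@@H](C)[C@]2(CC[C@]3(COC(=O)C3)O2)[C@@]2(C)CCCC(C)(C)[C@H]12 | target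

Total step count: 16. Longest linear sequence: 16 steps (1 → 31; compounds 2, 5, 8, 11 and 24 are purchased).

Steps most likely to fail

1. Step 8 (Proposed new method). What may go wrong: slow formation and low turnover of the hindered tetrasubstituted dienamine, competing addition of the catalyst amine to the nitroalkene or the vinyl ketone, and loss of enantio- or trans-selectivity in the first bond formation. Fallback (known chemistry, stoichiometric auxiliary, stepwise), from 15 back to 18: 15 and 1-phenylethylamine (of the handedness that ultimately delivers 18) are condensed (4 Å molecular sieves, toluene) to the N-(1-phenylethyl) imine F1. Warmed in THF, it reacts through its more substituted secondary enamine tautomer in the deracemising Michael addition known for chiral imines of α-branched ketones, here onto the tethered nitroalkene, which should give the monocyclic imine F2 with C10 and C5 in place. Aqueous acetic acid hydrolyses it to the nitro enone F3 and returns the amine. DBU in THF then closes ring B by intramolecular Michael addition of the nitronate to the vinyl ketone (the same C6–C7 bond) and equilibrates C6 and C8, which gives 18.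

2. Step 13. What may go wrong: the strongly basic, aggregated dianion may be too bulky for substitution at the neopentyl-type epoxide carbon and may instead abstract the C8 hydrogen, isomerising the spiro-epoxide to an allylic alkoxide. Fallback, from 23 back to 26, which builds the 1,1-disubstituted alkene after the C11–C12 bond: 23 is opened at C11 with 3-(trimethylsilyl)prop-2-ynyllithium (from 1-(trimethylsilyl)propyne and n-BuLi, THF/DMPU) to give the silyl alkyne F4. K2CO3 in MeOH removes the silyl group to give the terminal alkyne F5. Bromoboration with B-bromo-9-borabicyclo[3.3.1]nonane (excess, bromine to the internal carbon) and protonolysis with acetic acid give the 2-bromoalkene F6. Bromine–lithium exchange (excess t-BuLi, the two hydroxyls as lithium alkoxides) and alkylation of the alkenyllithium with oxirane give 26.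

3. Step 10. What may go wrong: insufficient discrimination between the two ring-B carbonyl groups, with over-reduction at C9 from its open α face. Fallback, from 18 back to 22, which removes the C9 carbonyl before the C6 ketone exists: 18 is methylenated first with excess Ph3P=CH2 (Ph3PCH3Br, KOt-Bu, toluene, 90 °C; the acidic nitro group is deprotonated and thereby protected under these conditions) to give the nitro alkene F7. A reductive Nef reaction (NaOMe, then buffered aqueous TiCl3), which spares the alkene, gives the ketone F8. NaBH4 then reduces the only carbonyl group from the α face to give 22.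

Further compounds
F1 | step 8 | (E)-2,4,8,8-tetramethyl-10-nitro-N-(1-phenylethyl)deca-1,9-dien-3-imine (the structures of F1 and F2 do not show the hand of the auxiliary) | C=C(C)C(=NC(C)c1ccccc1)C(C)CCCC(C)(C)/C=C/[N+](=O)[O-]
F2 | step 8 | 2-methyl-N-(1-phenylethyl)-1-[(1S,2S)-1,3,3-trimethyl-2-(nitromethyl)cyclohexyl]prop-2-en-1-imine | C=C(C)C(=NC(C)c1ccccc1)[C@@]2(C)CCCC(C)(C)[C@@H]2C[N+](=O)[O-]
F3 | step 8 | 2-methyl-1-[(1S,2S)-1,3,3-trimethyl-2-(nitromethyl)cyclohexyl]prop-2-en-1-one | C=C(C)C(=O)[C@@]1(C)CCCC(C)(C)[C@@H]1C[N+](=O)[O-]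
F4 | step 13 | (1R,3R,4R,4aS,8aS)-3,4a,8,8-tetramethyl-4-[4-(trimethylsilyl)but-3-yn-1-yl]decahydronaphthalene-1,4-diol | O[C@@H]1C[C@@H](C)[C@](O)(CCC#C[Si](C)(C)C)[C@@]2(C)CCCC(C)(C)[C@H]12
F5 | step 13 | (1R,3R,4R,4aS,8aS)-4-(but-3-yn-1-yl)-3,4a,8,8-tetramethyldecahydronaphthalene-1,4-diol | O[C@@H]1C[C@@H](C)[C@](O)(CCC#C)[C@@]2(C)CCCC(C)(C)[C@H]12
F6 | step 13 | (1R,3R,4R,4aS,8aS)-4-(3-bromobut-3-en-1-yl)-3,4a,8,8-tetramethyldecahydronaphthalene-1,4-diol | O[C@@H]1C[C@@H](C)[C@](O)(CCC(Br)=C)[C@@]2(C)CCCC(C)(C)[C@H]12
F7 | step 10 | (1S,3R,4aS,8aS)-3,4a,8,8-tetramethyl-4-methylidene-1-nitrodecahydronaphthalene | [O-][N+](=O)[C@H]1C[C@@H](C)C(=C)[C@@]2(C)CCCC(C)(C)[C@H]12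
F8 | step 10 | (3R,4aS,8aS)-3,4a,8,8-tetramethyl-4-methylideneoctahydronaphthalen-1(2H)-one | O=C1C[C@@H](C)C(=C)[C@@]2(C)CCCC(C)(C)[C@H]12
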